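No rate constants are to hand for this flask, but Friday's run gives a time, and a time is enough for a quick number.

all flasks: starting material 0.10 M
- Friday's: coupling partner 0.18 M; temperature 100 °C; the very flask that is asked about, followed so far
- Monday's: coupling partner 0.18 M; temperature 95 °C; run made earlier
- flask: coupling partner 0.180 M; temperature 100 °C; time 8.0 d

- Friday's (time / h: target / %): 10.0: 4; 15.0: 2; 20.0: 6; 30.0: 10; 50.0: 14; 72.0: 15; 120: 17
- Monday's (time / h: target / %): 10.0: 3; 15.0: 4; 20.0: 5; 30.0: 6; 50.0: 9; 72.0: 11; 120: 17

(scatter of a reading: 1.5 percentage points)

- teal: at 8.0 d add coupling partner, 50.0 % of the amount charged, then wait 4.0 d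
- violet: at 8.0 d raise the temperature by 10 K, then wait 4.0 d
- blue: change nothing and wait 4.0 d more
- amber: at 8.0 d take out 90 % of the target then present, then wait 4.0 d

- removed target is counted in
- the earlier runs were read with a standard deviation of 1.5 percentage points
- additions bring no volume worth counting

1. target, in percent of the starting material first charged, at 8.0 d
2. which option adds most target ("none" when 2 percentage points or less is all one gets) (teal / violet / blue / amber / none)
3. target present, with what was taken out counted in, in percent of the starting material first charged, after teal
4. target present, with what was taken out counted in, in percent of the starting material first charged, after blue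

Friday's flask rises and then flattens near 17 %. I take that last reading as the stopping level and define the stall half-life (a relaxation half-life, in the usual term) as the time in which the gap to that level falls to 0.5 of itself. The reading at 30.0 h gives it, with the scatter of the readings in it:

stall half-life = 30.0 h × ln(2) / ln(17 % / (17 % − 10 %)) = 23.4 h

half-lives up to the look: 8.0 d / 23.4 h = 8.19

half-lives in the further wait: 4.0 d / 23.4 h = 4.10

So I say about 17 % now, and blue adds little, since the gap left is 0.058 percentage points.

If one coupling partner goes into each target, c(coupling partner) stands near 0.163 M at that level, so I read the stop as a balance rather than a charge used up. Then amber reopens the gap, and the wait refills it: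

gain after amber = 90 % × 17 % × (1 − 0.5 ^ 4.10) = 14 points

The forecast you sent differs from me on the choice. It gives 17.2 % now, 17.4 % after blue, 23.5 % after teal, and picks teal, on this ground: “Partner loss fits this”. I pick amber.

The flask gives 18.2 % at 8.0 d, and amber adds most, 8.2 points, while teal reaches 20.6 % and blue 17.0 %. At 192 h, 84.7 % of the charged coupling partner was still free.

    starting material + coupling partner ⇌ intermediate (K = 0.430 L mol⁻¹, k = 1.70 L mol⁻¹ h⁻¹, Ea = 91.0 kJ mol⁻¹, ΔH = 8.00 kJ mol⁻¹)
    intermediate ⇌ target + released group (K = 0.0940 M, k = 0.0550 h⁻¹, Ea = 128 kJ mol⁻¹, ΔH = −27.0 kJ mol⁻¹)
    target ⇌ isomer of the product (K = 28.0, k = 0.00160 h⁻¹, Ea = 122 kJ mol⁻¹, ΔH = 10.0 kJ mol⁻¹)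
    (constants at 100 °C)

My 23.4 h counted 4.10 half-lives in the wait after amber and so gave 14 points, but of the 16 points taken out the flask regained 8.2 points, about half. The same count for this flask read at 5.0 d gives 5.13 half-lives and my level of 17 %, but it held 18.5 % of target then, and left to 1920 h it held 7.28 %.

(The data are calculated on assumed constants.)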